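## Retrosynthetic overview

1. Gnetofuran A ⇒ (global desilylation) its tetrasilyl ether ⇒ Heck disconnection of the aryl–vinyl bond into a 5-bromo-2-aryl-3-(silyloxymethyl)-2,3-dihydrobenzofuran and 3,5-bis(silyloxy)styrene.
2. Dihydrofuran ring ⇒ enantioselective palladium-catalysed oxyarylation of an (E)-coniferyl bis-silyl ether with 4-bromo-2-iodo-6-methoxyphenol; this forms C3–C3a, C2–O and both stereocentres in one step.
3. (E)-Coniferyl ether ⇒ Suzuki coupling of silylated 4-bromoguaiacol with the (E)-alkenylboronate from propargyl alcohol; both guaiacol-derived pieces ⇒ 4-bromoguaiacol ⇒ guaiacol ⇒ anisole.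
4. Styrene ⇒ vinyl bromide + the arylboronate from meta-selective iridium C–H borylation of bis-silylated resorcinol.
5. Ring order: the three benzene rings (A = benzofuran arene, B = guaiacyl, C = resorcinol) are carried in from anisole (twice) and resorcinol; the dihydrofuran ring is the only ring made, before the stilbene is attached.

Assumption: in step 8 the (R)-configured ligand is taken to give the (2R,3S) series; the sense of induction of this unprecedented step must be established experimentally, and the (S)-ligand is used if it is reversed.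

## Route

Step 1
Reactants: 1 anisole (methoxybenzene)
Product: 4 2-methoxyphenol (guaiacol), via (2-methoxyphenyl)lithium 2 (not isolated), via lithium trimethoxy(2-methoxyphenyl)borate 3 (not isolated)
Conditions: n-BuLi, TMEDA, Et2O, 0 °C → rt; B(OMe)3, −78 °C → rt; AcOH then 30% H2O2, 0 °C → rt
Reagents that add atoms: hydrogen peroxide, OO (phenol oxygen of 4); trimethyl borate, COB(OC)OC (boron and methoxy groups of 3 only); n-butyllithium, [Li]CCCC (lithium of 2 only)
Why: Directed ortho-metalation, in which the methoxy group directs lithiation to the ortho carbon, the aryllithium is trapped as the borate and the aryl group migrates from boron to oxygen on peroxide oxidation (ortho-lithiation/borylation–oxidation), so only the ortho-hydroxylated product forms.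

Step 2
Reactants: 4 2-methoxyphenol
Product: 5 4-bromo-2-methoxyphenol
Conditions: NBS (1.0 equiv), MeCN, −20 → 0 °C
Reagents that add atoms: N-bromosuccinimide, O=C1CCC(=O)N1Br
Why: Electrophilic aromatic bromination controlled by the free hydroxyl group, the stronger donor, which in MeCN without amine directs NBS para to itself.

Step 3
Reactants: 5 4-bromo-2-methoxyphenol
Product: 6 4-bromo-2-iodo-6-methoxyphenol
Conditions: NIS (1.05 equiv), TFA (cat.), MeCN, 0 °C → rt
Reagents that add atoms: N-iodosuccinimide, O=C1CCC(=O)N1I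
Why: Electrophilic aromatic iodination, in which the para position is blocked by bromine so the only carbon still activated by the hydroxyl group is the free ortho position C6.

Step 4
Reactants: 5 4-bromo-2-methoxyphenol
Product: 7 (4-bromo-2-methoxyphenoxy)triisopropylsilane
Conditions: TIPSCl, imidazole, DMF, rt
Reagents that add atoms: triisopropylsilyl chloride, CC(C)[Si](Cl)(C(C)C)C(C)C
Why: Imidazole-promoted silylation of a phenol, giving a bulky aryl silyl ether that tolerates the later phosphate-base and silver/palladium steps.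

Step 5
Reactants: 8 prop-2-yn-1-ol (propargyl alcohol)
Product: 9 tert-butyldimethyl(prop-2-yn-1-yloxy)silane
Conditions: TBSCl, imidazole, CH2Cl2, 0 °C → rt
Reagents that add atoms: tert-butyldimethylsilyl chloride, CC(C)(C)[Si](C)(C)Cl
Why: Standard imidazole-promoted silylation of a primary alcohol.

Step 6
Reactants: 9 tert-butyldimethyl(prop-2-yn-1-yloxy)silane
Product: 10 (E)-tert-butyldimethyl{[3-(4,4,5,5-tetramethyl-1,3,2-dioxaborolan-2-yl)allyl]oxy}silane
Conditions: HBpin (1.05 equiv), Cp2Zr(H)Cl (5 mol %), Et3N (10 mol %), neat, 60 °C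
Reagents that add atoms: pinacolborane, CC1(C)OBOC1(C)C
Why: Zirconocene hydride-catalysed hydroboration of a terminal alkyne, a syn and anti-Markovnikov addition of H–B that gives only the (E)-alkenylboronate.

Step 7
Reactants: 7 (4-bromo-2-methoxyphenoxy)triisopropylsilane; 10 (E)-tert-butyldimethyl{[3-(4,4,5,5-tetramethyl-1,3,2-dioxaborolan-2-yl)allyl]oxy}silane
Product: 11 (E)-tert-butyl({3-[3-methoxy-4-(triisopropylsilyloxy)phenyl]allyl}oxy)dimethylsilane
Conditions: Pd(dppf)Cl2 (3 mol %), K3PO4, THF/H2O (9:1), 60 °C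
Reagents that add atoms: none
Why: Suzuki–Miyaura coupling, which proceeds with retention of alkene geometry so the (E)-configuration of 10 is carried into 11.

Step 8
Reactants: 6 4-bromo-2-iodo-6-methoxyphenol; 11 (E)-tert-butyl({3-[3-methoxy-4-(triisopropylsilyloxy)phenyl]allyl}oxy)dimethylsilane
Product: 12 (2R,3S)-5-bromo-3-{[(tert-butyldimethylsilyl)oxy]methyl}-7-methoxy-2-[3-methoxy-4-(triisopropylsilyloxy)phenyl]-2,3-dihydrobenzofuran
Conditions: Pd2(dba)3 (2.5 mol %), (R)-DTBM-SEGPHOS (6 mol %), Ag2CO3 (1.1 equiv), acetone, 45 °C, dark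
Reagents that add atoms: none
Why: Proposed new method: an enantioselective intermolecular oxyarylation ([3+2] heteroannulation) of an acyclic (E)-β-substituted styrene with a 2-iodophenol, in which zerovalent palladium inserts into the C–I bond of 6 (much faster than into C–Br), Ag2CO3 strips iodide and deprotonates the phenol, the cationic arylpalladium carrying (R)-DTBM-SEGPHOS binds one face of the alkene of 11 and migratory insertion puts the aryl group on the CH2OTBS-bearing carbon and palladium on the benzylic carbon as an η3-benzyl (this fixes C3 as S in the enantio-determining step and slows β-hydride elimination), after which the tethered phenoxide forms the C2–O bond either by stereoretentive reductive elimination from the six-membered oxapalladacycle or through the ionised, quinone-methide-like benzylic carbon, both of which give the 2,3-trans ring and hence 2R; the closest known reaction types are the racemic palladium/silver oxyarylation of cyclic styrenes such as chromenes (pterocarpan synthesis) and the enantioselective Larock-type heteroannulation of 2-halophenols with 1,3-dienes.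

Step 9
Reactants: 13 resorcinol (benzene-1,3-diol)
Product: 14 1,3-bis(triisopropylsilyloxy)benzene
Conditions: TIPSCl (2.2 equiv), imidazole, DMF, rt
Reagents that add atoms: triisopropylsilyl chloride, CC(C)[Si](Cl)(C(C)C)C(C)C
Why: Standard imidazole-promoted double silylation of a diphenol.

Step 10
Reactants: 14 1,3-bis(triisopropylsilyloxy)benzene
Product: 15 2-[3,5-bis(triisopropylsilyloxy)phenyl]-4,4,5,5-tetramethyl-1,3,2-dioxaborolane
Conditions: [Ir(OMe)(cod)]2 (1.5 mol %), 4,4′-di-tert-butyl-2,2′-bipyridine (3 mol %), B2pin2 (1.0 equiv), THF, 80 °C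
Reagents that add atoms: bis(pinacolato)diboron, CC1(C)OB(OC1(C)C)B1OC(C)(C)C(C)(C)O1
Why: Iridium-catalysed aromatic C–H borylation is sterically controlled, so only the C–H bond meta to both silyloxy groups (C5), the one without an ortho substituent, is borylated.

Step 11
Reactants: 15 2-[3,5-bis(triisopropylsilyloxy)phenyl]-4,4,5,5-tetramethyl-1,3,2-dioxaborolane; 16 bromoethene (vinyl bromide)
Product: 17 3,5-bis(triisopropylsilyloxy)styrene
Conditions: Pd(PPh3)4 (3 mol %), vinyl bromide (1 M in THF, 3 equiv), K3PO4, THF/H2O, 60 °C, sealed tube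
Reagents that add atoms: none
Why: Suzuki–Miyaura coupling of an unhindered arylboronate with vinyl bromide, whose C–Br bond adds easily to zerovalent palladium, under phosphate base that aryl TIPS ethers tolerate.

Step 12
Reactants: 12 (2R,3S)-5-bromo-3-{[(tert-butyldimethylsilyl)oxy]methyl}-7-methoxy-2-[3-methoxy-4-(triisopropylsilyloxy)phenyl]-2,3-dihydrobenzofuran; 17 3,5-bis(triisopropylsilyloxy)styrene
Product: 18 (2R,3S)-5-[(E)-3,5-bis(triisopropylsilyloxy)styryl]-3-{[(tert-butyldimethylsilyl)oxy]methyl}-7-methoxy-2-[3-methoxy-4-(triisopropylsilyloxy)phenyl]-2,3-dihydrobenzofuran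
Conditions: Pd2(dba)3 (2 mol %), P(t-Bu)3·HBF4 (8 mol %), Cy2NMe (1.5 equiv), 1,4-dioxane, 80 °C
Reagents that add atoms: none
Why: Mizoroki–Heck reaction, in which electron-rich phosphine-ligated zerovalent palladium adds to the aryl bromide, syn insertion at the terminal styrene carbon and syn β-hydride elimination give the (E)-stilbene, and the amine base leaves the silyl ethers and both stereocentres untouched.

Step 13
Reactants: 18 (2R,3S)-5-[(E)-3,5-bis(triisopropylsilyloxy)styryl]-3-{[(tert-butyldimethylsilyl)oxy]methyl}-7-methoxy-2-[3-methoxy-4-(triisopropylsilyloxy)phenyl]-2,3-dihydrobenzofuran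
Product: 19 gnetofuran A
Conditions: TBAF (6 equiv), AcOH (6 equiv), THF, 0 °C → rt, argon
Reagents that add atoms: none
Why: Fluoride-driven cleavage of all four silyl ethers (Si–F bond formation), buffered with acetic acid so that no free phenoxide can open the dihydrofuran through a quinone methide, which leaves both stereocentres as set in step 8.

## Compound list

1 | anisole | COc1ccccc1 | starting material
2 | (2-methoxyphenyl)lithium | [Li]c1ccccc1OC | intermediate
3 | lithium trimethoxy(2-methoxyphenyl)borate | [Li+].COc1ccccc1[B-](OC)(OC)OC | intermediate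
4 | 2-methoxyphenol (guaiacol) | COc1ccccc1O | intermediate
5 | 4-bromo-2-methoxyphenol | COc1cc(Br)ccc1O | intermediate
6 | 4-bromo-2-iodo-6-methoxyphenol | COc1cc(Br)cc(I)c1O | intermediate
7 | (4-bromo-2-methoxyphenoxy)triisopropylsilane | COc1cc(Br)ccc1O[Si](C(C)C)(C(C)C)C(C)C | intermediate
8 | prop-2-yn-1-ol | C#CCO | starting material
9 | tert-butyldimethyl(prop-2-yn-1-yloxy)silane | C#CCO[Si](C)(C)C(C)(C)C | intermediate
10 | (E)-tert-butyldimethyl{[3-(4,4,5,5-tetramethyl-1,3,2-dioxaborolan-2-yl)allyl]oxy}silane | CC(C)(C)[Si](C)(C)OC/C=C/B1OC(C)(C)C(C)(C)O1 | intermediate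
11 | (E)-tert-butyl({3-[3-methoxy-4-(triisopropylsilyloxy)phenyl]allyl}oxy)dimethylsilane | COc1cc(/C=C/CO[Si](C)(C)C(C)(C)C)ccc1O[Si](C(C)C)(C(C)C)C(C)C | intermediate
12 | (2R,3S)-5-bromo-3-{[(tert-butyldimethylsilyl)oxy]methyl}-7-methoxy-2-[3-methoxy-4-(triisopropylsilyloxy)phenyl]-2,3-dihydrobenzofuran | COc1cc([C@@H]2Oc3c(OC)cc(Br)cc3[C@H]2CO[Si](C)(C)C(C)(C)C)ccc1O[Si](C(C)C)(C(C)C)C(C)C | intermediate
13 | resorcinol | Oc1cccc(O)c1 | starting material
14 | 1,3-bis(triisopropylsilyloxy)benzene | CC(C)[Si](Oc1cccc(O[Si](C(C)C)(C(C)C)C(C)C)c1)(C(C)C)C(C)C | intermediate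
15 | 2-[3,5-bis(triisopropylsilyloxy)phenyl]-4,4,5,5-tetramethyl-1,3,2-dioxaborolane | CC(C)[Si](Oc1cc(B2OC(C)(C)C(C)(C)O2)cc(O[Si](C(C)C)(C(C)C)C(C)C)c1)(C(C)C)C(C)C | intermediate
16 | bromoethene (vinyl bromide) | C=CBr | starting material
17 | 3,5-bis(triisopropylsilyloxy)styrene | C=Cc1cc(O[Si](C(C)C)(C(C)C)C(C)C)cc(O[Si](C(C)C)(C(C)C)C(C)C)c1 | intermediate
18 | (2R,3S)-5-[(E)-3,5-bis(triisopropylsilyloxy)styryl]-3-{[(tert-butyldimethylsilyl)oxy]methyl}-7-methoxy-2-[3-methoxy-4-(triisopropylsilyloxy)phenyl]-2,3-dihydrobenzofuran | COc1cc([C@@H]2Oc3c(OC)cc(/C=C/c4cc(O[Si](C(C)C)(C(C)C)C(C)C)cc(O[Si](C(C)C)(C(C)C)C(C)C)c4)cc3[C@H]2CO[Si](C)(C)C(C)(C)C)ccc1O[Si](C(C)C)(C(C)C)C(C)C | intermediate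
19 | gnetofuran A, 5-{(E)-2-[(2R,3S)-2-(4-hydroxy-3-methoxyphenyl)-3-(hydroxymethyl)-7-methoxy-2,3-dihydrobenzofuran-5-yl]vinyl}benzene-1,3-diol | COc1cc([C@@H]2Oc3c(OC)cc(/C=C/c4cc(O)cc(O)c4)cc3[C@H]2CO)ccc1O | target

## Step count

Total steps: 13.
Longest linear sequence: 7 steps (1, 2, 4, 7, 8, 12, 13). The other branches are 1–2–3 (three steps to 6), 5–6 (two steps to 10) and 9–10–11 (three steps to 17).

## Steps most likely to fail, with fallbacks

**Step 8 (the proposed new oxyarylation).** Risks are insertion with the wrong regiochemistry, Heck-type β-hydride elimination to the trisubstituted alkene instead of C–O closure, and low enantioselectivity. The fallback uses the known rhodium-carbene C–H insertion route to 2-aryl-2,3-dihydrobenzofuran-3-carboxylates. It sets out from 6 and 7 and comes back to the route at 12.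

Bromide 7 is lithiated (n-BuLi, THF, −78 °C) and trapped with paraformaldehyde to give [3-methoxy-4-(triisopropylsilyloxy)phenyl]methanol F1. Mitsunobu etherification of phenol 6 with this alcohol (PPh3, DIAD, THF) gives 5-bromo-1-iodo-3-methoxy-2-{[3-methoxy-4-(triisopropylsilyloxy)benzyl]oxy}benzene F2. Iodide-selective coupling with the Reformatsky reagent BrZnCH2CO2Me (Pd(PPh3)4, THF, 50 °C) gives methyl 2-(5-bromo-3-methoxy-2-{[3-methoxy-4-(triisopropylsilyloxy)benzyl]oxy}phenyl)acetate F3. Diazo transfer (p-acetamidobenzenesulfonyl azide, DBU, MeCN) gives methyl 2-(5-bromo-3-methoxy-2-{[3-methoxy-4-(triisopropylsilyloxy)benzyl]oxy}phenyl)-2-diazoacetate F4.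

Intramolecular insertion of the rhodium carbene into the benzylic C–H bond (Rh2(S-PTTL)4 or its enantiomer, whichever gives 2R; toluene, −60 °C) closes the ring to the cis ester methyl (2R,3S)-5-bromo-7-methoxy-2-[3-methoxy-4-(triisopropylsilyloxy)phenyl]-2,3-dihydrobenzofuran-3-carboxylate F5. Epimerisation at C3 (DBU, toluene, rt) gives the trans ester methyl (2R,3R)-5-bromo-7-methoxy-2-[3-methoxy-4-(triisopropylsilyloxy)phenyl]-2,3-dihydrobenzofuran-3-carboxylate F6. Reduction with i-Bu2AlH (CH2Cl2, −78 → 0 °C) gives {(2R,3S)-5-bromo-7-methoxy-2-[3-methoxy-4-(triisopropylsilyloxy)phenyl]-2,3-dihydrobenzofuran-3-yl}methanol F7, and silylation (TBSCl, imidazole) returns 12.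

**Step 12 (late-stage Heck reaction).** Risks are slow oxidative addition to the electron-rich bromide, some 1,1-diarylethene regioisomer and oligomerisation of the styrene. The fallback replaces the Heck reaction by a Suzuki–Miyaura coupling with a preformed (E)-alkenylboronate. It sets out from 17 and comes back at 18.

Cross-metathesis of 17 with vinylboronic acid pinacol ester (second-generation Grubbs catalyst, RuCl2(H2IMes)(PCy3)(=CHPh), CH2Cl2, 40 °C) gives (E)-2-[3,5-bis(triisopropylsilyloxy)styryl]-4,4,5,5-tetramethyl-1,3,2-dioxaborolane F8. Coupling of this boronate with bromide 12 (Pd(dppf)Cl2, K3PO4, dioxane/H2O, 80 °C) gives 18 with the (E)-geometry already fixed.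

**Step 13 (global desilylation).** The free polyphenolic stilbene is air- and base-sensitive and hard to purify if fluoride cleavage is not clean. The fallback isolates the product as its peracetate and releases it under acid instead of fluoride. It sets out from 18 and comes back at 19.

Compound 18 is treated with TBAF (THF, 0 °C) and the mixture is quenched in the same flask with Ac2O, Et3N and DMAP. This gives the stable, chromatographable 4-{(2R,3S)-3-(acetoxymethyl)-5-[(E)-3,5-diacetoxystyryl]-7-methoxy-2,3-dihydrobenzofuran-2-yl}-2-methoxyphenyl acetate F9. Acid-catalysed transesterification (catalytic AcCl in MeOH, 0 °C → rt) then gives 19 without any phenoxide being formed.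

## Further compounds

F1 | step 8 | [3-methoxy-4-(triisopropylsilyloxy)phenyl]methanol | COc1cc(CO)ccc1O[Si](C(C)C)(C(C)C)C(C)C
F2 | step 8 | 5-bromo-1-iodo-3-methoxy-2-{[3-methoxy-4-(triisopropylsilyloxy)benzyl]oxy}benzene | COc1cc(COc2c(I)cc(Br)cc2OC)ccc1O[Si](C(C)C)(C(C)C)C(C)C
F3 | step 8 | methyl 2-(5-bromo-3-methoxy-2-{[3-methoxy-4-(triisopropylsilyloxy)benzyl]oxy}phenyl)acetate | COC(=O)Cc1cc(Br)cc(OC)c1OCc1ccc(O[Si](C(C)C)(C(C)C)C(C)C)c(OC)c1
F4 | step 8 | methyl 2-(5-bromo-3-methoxy-2-{[3-methoxy-4-(triisopropylsilyloxy)benzyl]oxy}phenyl)-2-diazoacetate | COC(=O)C(=[N+]=[N-])c1cc(Br)cc(OC)c1OCc1ccc(O[Si](C(C)C)(C(C)C)C(C)C)c(OC)c1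
F5 | step 8 | methyl (2R,3S)-5-bromo-7-methoxy-2-[3-methoxy-4-(triisopropylsilyloxy)phenyl]-2,3-dihydrobenzofuran-3-carboxylate (cis) | COc1cc([C@@H]2Oc3c(OC)cc(Br)cc3[C@@H]2C(=O)OC)ccc1O[Si](C(C)C)(C(C)C)C(C)C
F6 | step 8 | methyl (2R,3R)-5-bromo-7-methoxy-2-[3-methoxy-4-(triisopropylsilyloxy)phenyl]-2,3-dihydrobenzofuran-3-carboxylate (trans) | COc1cc([C@@H]2Oc3c(OC)cc(Br)cc3[C@H]2C(=O)OC)ccc1O[Si](C(C)C)(C(C)C)C(C)C
F7 | step 8 | {(2R,3S)-5-bromo-7-methoxy-2-[3-methoxy-4-(triisopropylsilyloxy)phenyl]-2,3-dihydrobenzofuran-3-yl}methanol | COc1cc([C@@H]2Oc3c(OC)cc(Br)cc3[C@H]2CO)ccc1O[Si](C(C)C)(C(C)C)C(C)C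
F8 | step 12 | (E)-2-[3,5-bis(triisopropylsilyloxy)styryl]-4,4,5,5-tetramethyl-1,3,2-dioxaborolane | CC(C)[Si](Oc1cc(/C=C/B2OC(C)(C)C(C)(C)O2)cc(O[Si](C(C)C)(C(C)C)C(C)C)c1)(C(C)C)C(C)C
F9 | step 13 | 4-{(2R,3S)-3-(acetoxymethyl)-5-[(E)-3,5-diacetoxystyryl]-7-methoxy-2,3-dihydrobenzofuran-2-yl}-2-methoxyphenyl acetate | COc1cc([C@@H]2Oc3c(OC)cc(/C=C/c4cc(OC(C)=O)cc(OC(C)=O)c4)cc3[C@H]2COC(C)=O)ccc1OC(C)=O
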